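**Retrosynthetic overview**

1. The strategy rests on the lavandulyl chain on ring A, ArCH2(C1)–C2H(isopropenyl)–C3H2–C4H=C5Me2. Its only stereocentre, C2, carries the isopropenyl group, which is the ene-adduct pattern of an ArCH2–CH=CMe2 (C-prenyl) unit. The C2–C3 bond is therefore cut to the prenyl alkene of triacetate 4 and ethyl glyoxylate 5.
2. Ene adduct 6 is taken on by removing its carbinol oxygen, exchanging acetates for MOM ethers, reducing the ester to the aldehyde and installing C4=C5 by isopropylidene Wittig olefination, giving arene 12.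
3. Ring A is acetylated by ortho-lithiation at one of its two equivalent free positions (14). Claisen–Schmidt condensation with ring B aldehyde 16 and removal of four MOM groups give the chalcone.
4. Triacetate 4 comes from phloroglucinol 1 by C-prenylation with 2 and acetylation.
5. No ring is formed in the route: rings A and B are bought as 1 and 15.

Key step: step 3

Assumption: with a trisubstituted alkene the (BINOLate)TiCl2 catalyst is taken to favour the syn adduct, and the (S)-ligand to give the 2S carbinol; if the major adduct proves to be 3S, the antipodal ligand is used, since only C3 of the adduct is carried into the target.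

**Route**

Step 1
Reactants: 1 phloroglucinol; 2 prenyl bromide
Product: 3 2-(3-methylbut-2-en-1-yl)benzene-1,3,5-triol (2-prenylphloroglucinol)
Conditions: KOH (1 equiv), H2O, 0 °C → rt, 1 in threefold excess, argon
Reagents that add atoms: none
Why: C-alkylation of the ambident phloroglucinolate (enolate-type allylation) is favoured in water, where the phenoxide oxygens are hydrogen-bonded and the soft allylic bromide attacks carbon; the excess of 1 should hold back di- and triprenylation.

Step 2
Reactants: 3 2-prenylphloroglucinol
Product: 4 2-(3-methylbut-2-en-1-yl)benzene-1,3,5-triyl triacetate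
Conditions: Ac2O, pyridine, DMAP (cat.), rt
Reagents that add atoms: acetic anhydride, CC(=O)OC(C)=O
Why: DMAP-catalysed O-acylation of the three phenols is routine and turns the electron-rich ring into a deactivated triacetate that should no longer compete as a nucleophile in step 3.

Step 3
Reactants: 4 2-prenylphloroglucinol triacetate; 5 ethyl glyoxylate (freshly distilled)
Product: 6 ethyl (2S,3R)-2-hydroxy-4-methyl-3-[(2,4,6-triacetoxyphenyl)methyl]pent-4-enoate
Conditions: (S)-BINOL/TiCl2(OiPr)2 (10–20 mol %), 4 Å MS, CH2Cl2, −30 → 0 °C, 4 in slight excess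
Reagents that add atoms: none
Why: The titanium centre chelates the glyoxylate through its aldehyde and ester oxygens; the CH carbon of the prenyl alkene attacks the activated aldehyde carbon while a hydrogen of one of the two allylic methyl groups passes to the carbonyl oxygen through a six-membered transition state, so the new C–C bond joins the future stereocentre to the future prenyl CH2 carbon and the double bond moves into the isopropenyl position. The closest known reaction type is the (BINOLate)titanium-catalysed asymmetric glyoxylate-ene reaction of trisubstituted alkenes, and no ring is closed. The carbinol centre C2 is set by the ligand, which shields one face of the chelated aldehyde ((S)-BINOL, 2S expected), and C3 is set by the preferred orientation of the CH2Ar group in the ordered ene transition state (syn adduct expected, hence 3R). Regioselectivity follows from the build-up of positive charge on the tertiary CMe2 carbon, which also excludes abstraction of a benzylic hydrogen; Friedel–Crafts hydroxyalkylation is suppressed by the three electron-withdrawing acetates, and a second ene reaction at the new, hindered isopropenyl group is limited by keeping 4 in excess. The minor anti diastereomer would lead to the enantiomeric side chain once C2 is deoxygenated, so it is to be removed by chromatography here or after step 4.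

Step 4
Reactants: 6 ene adduct
Product: 7 ethyl (2S,3R)-2-acetoxy-4-methyl-3-[(2,4,6-triacetoxyphenyl)methyl]pent-4-enoate
Conditions: Ac2O, pyridine, DMAP (cat.), CH2Cl2, rt
Reagents that add atoms: acetic anhydride, CC(=O)OC(C)=O
Why: DMAP-catalysed acetylation of the secondary α-hydroxy ester turns the carbinol oxygen into a carboxylate leaving group for the electron-transfer deoxygenation of step 5 and gives a second chance to separate the minor diastereomer.

Step 5
Reactants: 7 α-acetoxy ester
Product: 8 ethyl (3S)-4-methyl-3-[(2,4,6-triacetoxyphenyl)methyl]pent-4-enoate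
Conditions: SmI2 (2.5 equiv), THF–HMPA, MeOH, −78 °C
Reagents that add atoms: none
Why: Reduction of an α-acyloxy ester by SmI2 proceeds by two single-electron transfers that expel the α-acetate and give a samarium enolate, which methanol protonates, so C2 becomes CH2 while the β-stereocentre, which has no acidic hydrogen, is untouched (the descriptor changes to S only through the priority switch); aryl acetates should survive at low temperature, and any that are lost would be removed in step 6 anyway.

Step 6
Reactants: 8 deoxygenated triacetate ester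
Product: 9 ethyl (3S)-4-methyl-3-[(2,4,6-trihydroxyphenyl)methyl]pent-4-enoate
Conditions: K2CO3 (cat.), degassed EtOH, 0 °C → rt; neutral buffered work-up
Reagents that add atoms: none
Why: Base-catalysed transesterification cleaves the reactive aryl acetates far faster than the alkyl ester, ethanol as solvent leaves the ethyl ester unchanged, and exclusion of air and acid protects the electron-rich triol and its isopropenyl group.

Step 7
Reactants: 9 triol ester
Product: 10 ethyl (3S)-4-methyl-3-{[2,4,6-tris(methoxymethoxy)phenyl]methyl}pent-4-enoate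
Conditions: MOMCl (4 equiv), i-Pr2NEt, CH2Cl2, 0 °C → rt
Reagents that add atoms: chloromethyl methyl ether (MOMCl), COCCl
Why: O-alkylation of the phenols with the hard electrophile MOMCl under amine base (Williamson-type etherification) gives the tris-MOM ether, which is stable to hydride, ylide, organolithium and hydroxide and later directs the ortho-lithiation.

Step 8
Reactants: 10 tris-MOM ester
Product: 11 (3S)-4-methyl-3-{[2,4,6-tris(methoxymethoxy)phenyl]methyl}pent-4-enal
Conditions: i-Bu2AlH (1.1 equiv), CH2Cl2, −78 °C; aq KNa tartrate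
Reagents that add atoms: none
Why: Partial reduction of the ester with one equivalent of i-Bu2AlH at −78 °C stops at the tetrahedral aluminium hemiacetal, which releases the aldehyde only on work-up, and the stereocentre is β to the carbonyl and cannot epimerise.

Step 9
Reactants: 11 aldehyde
Product: 12 1,3,5-tris(methoxymethoxy)-2-[(2R)-5-methyl-2-(prop-1-en-2-yl)hex-4-en-1-yl]benzene
Conditions: i-PrPPh3 iodide, n-BuLi, THF, 0 °C; then 11, −78 °C → rt
Reagents that add atoms: isopropyltriphenylphosphonium iodide, CC(C)[P+](c1ccccc1)(c1ccccc1)c1ccccc1.[I-]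
Why: Wittig olefination with the unstabilised isopropylidene ylide converts the aldehyde into the trisubstituted alkene and completes the prenyl arm of the lavandulyl chain, with no E/Z issue because the ylide carbon bears two methyl groups.

Step 10
Reactants: 12 tris-MOM lavandulyl arene
Product: 14 1-{2,4,6-tris(methoxymethoxy)-3-[(2R)-5-methyl-2-(prop-1-en-2-yl)hex-4-en-1-yl]phenyl}ethan-1-one, via aryllithium 13 (not isolated)
Conditions: n-BuLi (1.2 equiv), THF, 0 °C; MeC(O)N(OMe)Me, −78 °C → rt; H2O
Reagents that add atoms: N-methoxy-N-methylacetamide, CC(=O)N(C)OC; n-butyllithium, [Li]CCCC (its lithium stands only in intermediate 13)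
Why: Directed ortho-metalation removes the ring hydrogen flanked by two OMOM groups (the two free ring positions are equivalent, so one ketone results), and the aryllithium is acylated by the Weinreb amide, whose chelated tetrahedral intermediate prevents over-addition.

Step 11
Reactants: 15 2-hydroxy-4-methoxybenzaldehyde
Product: 16 4-methoxy-2-(methoxymethoxy)benzaldehyde
Conditions: MOMCl, i-Pr2NEt, CH2Cl2, 0 °C → rt
Reagents that add atoms: chloromethyl methyl ether (MOMCl), COCCl
Why: Standard MOM etherification masks the phenol, which would otherwise form an unreactive phenoxide-conjugated aldehyde in the base-mediated condensation.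

Step 12
Reactants: 14 tris-MOM acetophenone; 16 MOM-protected aldehyde
Product: 17 (2E)-3-[4-methoxy-2-(methoxymethoxy)phenyl]-1-{2,4,6-tris(methoxymethoxy)-3-[(2R)-5-methyl-2-(prop-1-en-2-yl)hex-4-en-1-yl]phenyl}prop-2-en-1-one
Conditions: KOH, EtOH–H2O, 0 °C → rt, dark
Reagents that add atoms: none
Why: In this Claisen–Schmidt condensation the methyl ketone enolate adds to the non-enolisable aldehyde and the aldol loses water under the basic conditions to give the thermodynamically favoured E-enone, while all MOM ethers are stable to hydroxide.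

Step 13
Reactants: 17 tetrakis-MOM chalcone
Product: 18 (2E)-3-(2-hydroxy-4-methoxyphenyl)-1-{2,4,6-trihydroxy-3-[(2R)-5-methyl-2-(prop-1-en-2-yl)hex-4-en-1-yl]phenyl}prop-2-en-1-one (target, CNP0245273.1)
Conditions: 3 M aq HCl, MeOH, rt → 40 °C, dark, argon
Reagents that add atoms: none
Why: Acid-catalysed acetal exchange of the four aryl MOM ethers with methanol should release the phenols under mild conditions of the kind prenylated chalcones generally tolerate, and the stereocentre is not involved.

**Compound list**

1 | phloroglucinol | Oc1cc(O)cc(O)c1 | starting material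
2 | prenyl bromide | CC(C)=CCBr | starting material
3 | 2-(3-methylbut-2-en-1-yl)benzene-1,3,5-triol | CC(C)=CCc1c(O)cc(O)cc1O | intermediate
4 | 2-(3-methylbut-2-en-1-yl)benzene-1,3,5-triyl triacetate | CC(C)=CCc1c(OC(C)=O)cc(OC(C)=O)cc1OC(C)=O | intermediate
5 | ethyl glyoxylate | CCOC(=O)C=O | starting material
6 | ethyl (2S,3R)-2-hydroxy-4-methyl-3-[(2,4,6-triacetoxyphenyl)methyl]pent-4-enoate | C=C(C)[C@H]([C@H](O)C(=O)OCC)Cc1c(OC(C)=O)cc(OC(C)=O)cc1OC(C)=O | intermediate
7 | ethyl (2S,3R)-2-acetoxy-4-methyl-3-[(2,4,6-triacetoxyphenyl)methyl]pent-4-enoate | C=C(C)[C@H]([C@H](OC(C)=O)C(=O)OCC)Cc1c(OC(C)=O)cc(OC(C)=O)cc1OC(C)=O | intermediate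
8 | ethyl (3S)-4-methyl-3-[(2,4,6-triacetoxyphenyl)methyl]pent-4-enoate | C=C(C)[C@H](CC(=O)OCC)Cc1c(OC(C)=O)cc(OC(C)=O)cc1OC(C)=O | intermediate
9 | ethyl (3S)-4-methyl-3-[(2,4,6-trihydroxyphenyl)methyl]pent-4-enoate | C=C(C)[C@H](CC(=O)OCC)Cc1c(O)cc(O)cc1O | intermediate
10 | ethyl (3S)-4-methyl-3-{[2,4,6-tris(methoxymethoxy)phenyl]methyl}pent-4-enoate | C=C(C)[C@H](CC(=O)OCC)Cc1c(OCOC)cc(OCOC)cc1OCOC | intermediate
11 | (3S)-4-methyl-3-{[2,4,6-tris(methoxymethoxy)phenyl]methyl}pent-4-enal | C=C(C)[C@H](CC=O)Cc1c(OCOC)cc(OCOC)cc1OCOC | intermediate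
12 | 1,3,5-tris(methoxymethoxy)-2-[(2R)-5-methyl-2-(prop-1-en-2-yl)hex-4-en-1-yl]benzene | C=C(C)[C@H](CC=C(C)C)Cc1c(OCOC)cc(OCOC)cc1OCOC | intermediate
13 | {2,4,6-tris(methoxymethoxy)-3-[(2R)-5-methyl-2-(prop-1-en-2-yl)hex-4-en-1-yl]phenyl}lithium | C=C(C)[C@H](CC=C(C)C)Cc1c(OCOC)cc(OCOC)c([Li])c1OCOC | intermediate (not isolated)
14 | 1-{2,4,6-tris(methoxymethoxy)-3-[(2R)-5-methyl-2-(prop-1-en-2-yl)hex-4-en-1-yl]phenyl}ethan-1-one | C=C(C)[C@H](CC=C(C)C)Cc1c(OCOC)cc(OCOC)c(C(C)=O)c1OCOC | intermediate
15 | 2-hydroxy-4-methoxybenzaldehyde | COc1ccc(C=O)c(O)c1 | starting material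
16 | 4-methoxy-2-(methoxymethoxy)benzaldehyde | COCOc1cc(OC)ccc1C=O | intermediate
17 | (2E)-3-[4-methoxy-2-(methoxymethoxy)phenyl]-1-{2,4,6-tris(methoxymethoxy)-3-[(2R)-5-methyl-2-(prop-1-en-2-yl)hex-4-en-1-yl]phenyl}prop-2-en-1-one | C=C(C)[C@H](CC=C(C)C)Cc1c(OCOC)cc(OCOC)c(C(=O)/C=C/c2ccc(OC)cc2OCOC)c1OCOC | intermediate
18 | (2E)-3-(2-hydroxy-4-methoxyphenyl)-1-{2,4,6-trihydroxy-3-[(2R)-5-methyl-2-(prop-1-en-2-yl)hex-4-en-1-yl]phenyl}prop-2-en-1-one | C=C(C)[C@H](CC=C(C)C)Cc1c(O)cc(O)c(C(=O)/C=C/c2ccc(OC)cc2O)c1O | target

**Totals and risks**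

Total step count: 13. Longest linear sequence: 12 (steps 1–10, 12 and 13; step 11 is a one-step side branch).

Steps most likely to fail:

1. Step 3 (key step). The hindered, acetate-rich trisubstituted alkene may turn over slowly, the acetates may bind the Lewis acid, the syn/anti or facial selectivity may be insufficient, and the isopropenyl group of the product may react with glyoxylate a second time. The fallback replaces catalyst control by a racemic ene reaction and resolution; it sets out from 4 and returns at 8. Triacetate 4 and 5 are combined with stoichiometric SnCl4 in CH2Cl2 at −78 °C, an achiral Lewis-acid ene reaction expected to favour the anti adduct, to give the racemic anti adduct F1. Acylation of F1 with (1S)-camphanic chloride (pyridine, DMAP) gives the (2R,3R) camphanate F2 and its (2S,3S) diastereomer F3, which are separated by crystallisation or chromatography. Treatment of F2 with SmI2 in THF–HMPA–MeOH, as in step 5, expels the camphanate and delivers 8.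

2. Step 13. During removal of four MOM groups, an ortho phenol may add to the protonated isopropenyl or prenyl double bond (chroman formation), and the 2'-hydroxychalcone may close to the flavanone. The fallback avoids Brønsted acid by going through aryl silyl ethers; it sets out from 17 and returns at 18. Chalcone 17 is treated with TMSOTf and 2,2'-bipyridyl in CH2Cl2 at 0 °C, which transfers the methoxymethyl groups to the bipyridyl and leaves the tetrakis(trimethylsilyl) ether F5. Addition of water at rt then hydrolyses the aryl silyl ethers to 18.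

3. Step 10. The hindered aryllithium may deprotonate the acetyl donor instead of adding to it, returning 12, and some lateral metalation may occur. The fallback replaces acyl transfer by carbonyl addition and oxidation; it sets out from 12 (through aryllithium 13) and returns at 14. Aryllithium 13 is quenched with acetaldehyde at −78 °C to give the carbinol F4 as a mixture of carbinol epimers, and F4 is oxidised with Dess–Martin periodinane (NaHCO3, CH2Cl2) to 14.

Further compounds
F1 | step 3 | racemic ethyl (2R*,3R*)-2-hydroxy-4-methyl-3-[(2,4,6-triacetoxyphenyl)methyl]pent-4-enoate (anti; one enantiomer drawn) | C=C(C)[C@H]([C@@H](O)C(=O)OCC)Cc1c(OC(C)=O)cc(OC(C)=O)cc1OC(C)=O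
F2 | step 3 | ethyl (2R,3R)-4-methyl-3-[(2,4,6-triacetoxyphenyl)methyl]-2-{[(1S,4R)-4,7,7-trimethyl-3-oxo-2-oxabicyclo[2.2.1]heptane-1-carbonyl]oxy}pent-4-enoate | C=C(C)[C@H]([C@@H](OC(=O)[C@@]12CC[C@@](C)(C(=O)O1)C2(C)C)C(=O)OCC)Cc1c(OC(C)=O)cc(OC(C)=O)cc1OC(C)=O
F3 | step 3 | ethyl (2S,3S)-4-methyl-3-[(2,4,6-triacetoxyphenyl)methyl]-2-{[(1S,4R)-4,7,7-trimethyl-3-oxo-2-oxabicyclo[2.2.1]heptane-1-carbonyl]oxy}pent-4-enoate | C=C(C)[C@@H]([C@H](OC(=O)[C@@]12CC[C@@](C)(C(=O)O1)C2(C)C)C(=O)OCC)Cc1c(OC(C)=O)cc(OC(C)=O)cc1OC(C)=O
F4 | step 10 | 1-{2,4,6-tris(methoxymethoxy)-3-[(2R)-5-methyl-2-(prop-1-en-2-yl)hex-4-en-1-yl]phenyl}ethan-1-ol (both carbinol epimers) | C=C(C)[C@H](CC=C(C)C)Cc1c(OCOC)cc(OCOC)c(C(C)O)c1OCOC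
F5 | step 13 | (2E)-3-[4-methoxy-2-(trimethylsilyloxy)phenyl]-1-{2,4,6-tris(trimethylsilyloxy)-3-[(2R)-5-methyl-2-(prop-1-en-2-yl)hex-4-en-1-yl]phenyl}prop-2-en-1-one | C=C(C)[C@H](CC=C(C)C)Cc1c(O[Si](C)(C)C)cc(O[Si](C)(C)C)c(C(=O)/C=C/c2ccc(OC)cc2O[Si](C)(C)C)c1O[Si](C)(C)C
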